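Ring B of colpol is a 5-alkylresorcinol whose C2, the carbon between the two C–OH carbons, carries bromine. As C2 of a cyclohexane-1,3-dione it is the only doubly activated carbon, so ring B is built saturated, brominated there and aromatised afterwards.
Retrosynthetic cuts, in order: Z-alkene back to alkyne; C2–Br and the aromaticity of ring B back to a 5-substituted cyclohexane-1,3-dione; ring B bonds C5–C6 and C1–C2 (methyl enone plus dimethyl malonate); the enone C=C (Wittig); the benzylic CH2–C(sp) bond to ring A.
Forward, the chain grows from ring A: benzylic bromide, but-3-yn-1-ol, keto ylide; malonate then closes ring B, which is decarboxylated, dibrominated at C2 and aromatised.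
The central unsaturation stays an alkyne until ring B is aromatic, because an internal alkyne takes up electrophilic bromine far more slowly than a cis-alkene and has no geometry to lose.
There is no stereocentre; the Z-alkene comes from syn addition of H2 to the alkyne over poisoned palladium in the second-last step.

Key step: step 7

Assumption: compounds 12 to 16 are drawn as keto tautomers although the diones are largely enolised, and their ring or chain stereocentres form as racemic mixtures that later steps erase, so no stereodescriptors are given for them.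

Step 1
Reactants: 1 4-bromo-2,5-dimethoxybenzaldehyde
Product: 2 4-bromo-2-hydroxy-5-methoxybenzaldehyde
Conditions: BCl3 (1.2 equiv), CH2Cl2, −78 °C to 0 °C; then H2O
Reagents that add atoms: none
Why: BCl3 chelates between the aldehyde oxygen and the ortho methoxy oxygen, so this chelation-directed Lewis-acid O-demethylation should remove only the C2 methyl group and keep the C5 methoxy group that the target needs.

Step 2
Reactants: 2 4-bromo-2-hydroxy-5-methoxybenzaldehyde
Product: 3 4-bromo-5-methoxy-2-(methoxymethoxy)benzaldehyde
Conditions: MOMCl, iPr2NEt, CH2Cl2, 0 °C to rt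
Reagents that add atoms: chloromethyl methyl ether, COCCl
Why: O-alkylation of the phenol with the reactive chloromethyl ether (MOM protection) should give an acetal that tolerates the hydride, copper, alkoxide and bromine steps ahead and is removed by acid at the end.

Step 3
Reactants: 3 4-bromo-5-methoxy-2-(methoxymethoxy)benzaldehyde
Product: 4 [4-bromo-5-methoxy-2-(methoxymethoxy)phenyl]methanol
Conditions: NaBH4, MeOH, 0 °C
Reagents that add atoms: none
Why: Borohydride reduction of the aldehyde is chemoselective and should leave the aryl bromide, the methyl ether and the MOM acetal untouched.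

Step 4
Reactants: 4 [4-bromo-5-methoxy-2-(methoxymethoxy)phenyl]methanol
Product: 5 1-bromo-4-(bromomethyl)-2-methoxy-5-(methoxymethoxy)benzene
Conditions: CBr4, PPh3, CH2Cl2, 0 °C
Reagents that add atoms: carbon tetrabromide, BrC(Br)(Br)Br
Why: The Appel reaction converts the benzylic alcohol through its alkoxyphosphonium salt under essentially neutral conditions, which should spare the acid-labile MOM ether; the bromide is used at once.

Step 5
Reactants: 5 1-bromo-4-(bromomethyl)-2-methoxy-5-(methoxymethoxy)benzene; 6 but-3-yn-1-ol
Product: 7 5-[4-bromo-5-methoxy-2-(methoxymethoxy)phenyl]pent-3-yn-1-ol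
Conditions: 6 (1.5 equiv), CuI (10 mol%), NaI (10 mol%), K2CO3, DMF, rt
Reagents that add atoms: none
Why: The copper acetylide formed in situ should displace the benzylic bromide (copper-catalysed sp–sp3 alkynylation of a benzylic halide) at room temperature, where neither the aryl C–Br bond nor the free primary alcohol reacts.

Step 6
Reactants: 7 5-[4-bromo-5-methoxy-2-(methoxymethoxy)phenyl]pent-3-yn-1-ol; 8 1-(triphenylphosphoranylidene)propan-2-one
Product: 10 (E)-8-[4-bromo-5-methoxy-2-(methoxymethoxy)phenyl]oct-3-en-6-yn-2-one, via alkynal 9 (not isolated)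
Conditions: Dess–Martin periodinane, NaHCO3, CH2Cl2, 0 °C; then 8 (2 equiv), 0 °C to rt
Reagents that add atoms: none
Why: Buffered Dess–Martin oxidation should give the beta,gamma-alkynyl aldehyde without base, and the stabilised ylide traps it in the same flask (Wittig olefination) before propargyl-to-allenyl isomerisation sets in, stabilised ylides giving the E-enone.

Step 7
Reactants: 10 (E)-8-[4-bromo-5-methoxy-2-(methoxymethoxy)phenyl]oct-3-en-6-yn-2-one; 11 dimethyl malonate
Product: 13 methyl 6-{4-[4-bromo-5-methoxy-2-(methoxymethoxy)phenyl]but-2-yn-1-yl}-2,4-dioxocyclohexane-1-carboxylate, via Michael adduct 12 (not isolated)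
Conditions: 11 (1.2 equiv), NaH (0.1 equiv), THF, 0 °C; then NaOMe (1.5 equiv), MeOH, 60 °C; AcOH quench
Reagents that add atoms: none
Why: Sodium dimethyl malonate, made with catalytic NaH so that malonate anion is the only base present, should add to C4 of the enone (Michael addition), the resulting ketone enolate being quenched by the acidic malonate C–H; NaOMe in MeOH then forms the methyl-ketone enolate, which attacks one malonate ester and expels methoxide (Claisen condensation), and the product is drawn out of the equilibria as the sodium enolate of a vinylogous acid. The closest known reaction type is the Michael–Claisen annulation of 4-alkylbut-3-en-2-ones with malonic esters that gives 5-alkylcyclohexane-1,3-diones. The six-membered ring closes in the 6-(enolendo)-exo-trig mode, and the other ketone enolate could only give a four-membered ring. The two ring stereocentres (C1 and C6) arise without control and need none, because decarboxylation and aromatisation remove both. The selectivity required is conjugate addition ahead of deprotonation at the propargylic C5, which is gamma to the ketone; the unhindered E-enone, the soft and weakly basic malonate anion, the excess of malonate over base at 0 °C and the late addition of alkoxide should secure it.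

Step 8
Reactants: 13 methyl 6-{4-[4-bromo-5-methoxy-2-(methoxymethoxy)phenyl]but-2-yn-1-yl}-2,4-dioxocyclohexane-1-carboxylate
Product: 15 5-{4-[4-bromo-5-methoxy-2-(methoxymethoxy)phenyl]but-2-yn-1-yl}cyclohexane-1,3-dione, via keto acid 14 (not isolated)
Conditions: NaOH, H2O/MeOH, 70 °C; then aq. HCl to pH 3, 50 °C
Reagents that add atoms: none
Why: Saponification followed by mild acidification releases a vinylogous beta-keto acid that should lose CO2 on gentle warming (decarboxylation), the standard route from such annulation products to 5-substituted cyclohexane-1,3-diones, and pH 3 is mild enough for the MOM acetal.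

Step 9
Reactants: 15 5-{4-[4-bromo-5-methoxy-2-(methoxymethoxy)phenyl]but-2-yn-1-yl}cyclohexane-1,3-dione
Product: 17 2-bromo-5-{4-[4-bromo-5-methoxy-2-(methoxymethoxy)phenyl]but-2-yn-1-yl}benzene-1,3-diol, via 2,2-dibromodione 16 (not isolated)
Conditions: NBS (2.0 equiv), CH2Cl2, 0 °C; then LiBr, Li2CO3, DMF, 100 °C
Reagents that add atoms: N-bromosuccinimide, O=C1CCC(=O)N1Br
Why: In this halogenative aromatisation of a cyclohexane-1,3-dione the enol should take up both bromines at C2, far faster than the alkyne or the alkoxy-substituted ring A can react; bromide then shuttles one bromine to C4, HBr is lost across C4–C5 (dehydrobromination) and tautomerisation gives the 2-bromoresorcinol, the carbonate buffer protecting the MOM group.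

Step 10
Reactants: 17 2-bromo-5-{4-[4-bromo-5-methoxy-2-(methoxymethoxy)phenyl]but-2-yn-1-yl}benzene-1,3-diol
Product: 18 2-bromo-5-{(2Z)-4-[4-bromo-5-methoxy-2-(methoxymethoxy)phenyl]but-2-en-1-yl}benzene-1,3-diol
Conditions: H2 (1 atm), Pd/CaCO3 poisoned with Pb(OAc)2, quinoline, EtOAc, rt
Reagents that add atoms: none
Why: Lindlar semihydrogenation delivers both hydrogens to the same face of the alkyne on the poisoned palladium surface, so the Z-alkene should form, while quinoline and low pressure hold back over-reduction and C–Br hydrogenolysis.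

Step 11
Reactants: 18 2-bromo-5-{(2Z)-4-[4-bromo-5-methoxy-2-(methoxymethoxy)phenyl]but-2-en-1-yl}benzene-1,3-diol
Product: 19 colpol
Conditions: HCl, MeOH, 40 °C
Reagents that add atoms: none
Why: Acid-catalysed methanolysis of the acetal (MOM removal) should free the ring A phenol under conditions that leave the aryl methyl ether, both aryl bromides and the Z-alkene unchanged.

Compound list
1 | 4-bromo-2,5-dimethoxybenzaldehyde | COc1cc(C=O)c(OC)cc1Br | starting material
2 | 4-bromo-2-hydroxy-5-methoxybenzaldehyde | COc1cc(C=O)c(O)cc1Br | intermediate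
3 | 4-bromo-5-methoxy-2-(methoxymethoxy)benzaldehyde | COCOc1cc(Br)c(OC)cc1C=O | intermediate
4 | [4-bromo-5-methoxy-2-(methoxymethoxy)phenyl]methanol | COCOc1cc(Br)c(OC)cc1CO | intermediate
5 | 1-bromo-4-(bromomethyl)-2-methoxy-5-(methoxymethoxy)benzene | COCOc1cc(Br)c(OC)cc1CBr | intermediate
6 | but-3-yn-1-ol | C#CCCO | starting material
7 | 5-[4-bromo-5-methoxy-2-(methoxymethoxy)phenyl]pent-3-yn-1-ol | COCOc1cc(Br)c(OC)cc1CC#CCCO | intermediate
8 | 1-(triphenylphosphoranylidene)propan-2-one | CC(=O)C=P(c1ccccc1)(c1ccccc1)c1ccccc1 | starting material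
9 | 5-[4-bromo-5-methoxy-2-(methoxymethoxy)phenyl]pent-3-ynal | COCOc1cc(Br)c(OC)cc1CC#CCC=O | intermediate
10 | (E)-8-[4-bromo-5-methoxy-2-(methoxymethoxy)phenyl]oct-3-en-6-yn-2-one | CC(=O)/C=C/CC#CCc1cc(OC)c(Br)cc1OCOC | intermediate
11 | dimethyl malonate | COC(=O)CC(=O)OC | starting material
12 | dimethyl 2-{1-[4-bromo-5-methoxy-2-(methoxymethoxy)phenyl]-7-oxooct-2-yn-5-yl}propanedioate | CC(=O)CC(CC#CCc1cc(OC)c(Br)cc1OCOC)C(C(=O)OC)C(=O)OC | intermediate
13 | methyl 6-{4-[4-bromo-5-methoxy-2-(methoxymethoxy)phenyl]but-2-yn-1-yl}-2,4-dioxocyclohexane-1-carboxylate | COC(=O)C1C(=O)CC(=O)CC1CC#CCc1cc(OC)c(Br)cc1OCOC | intermediate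
14 | 6-{4-[4-bromo-5-methoxy-2-(methoxymethoxy)phenyl]but-2-yn-1-yl}-2,4-dioxocyclohexane-1-carboxylic acid | OC(=O)C1C(=O)CC(=O)CC1CC#CCc1cc(OC)c(Br)cc1OCOC | intermediate
15 | 5-{4-[4-bromo-5-methoxy-2-(methoxymethoxy)phenyl]but-2-yn-1-yl}cyclohexane-1,3-dione | O=C1CC(=O)CC(CC#CCc2cc(OC)c(Br)cc2OCOC)C1 | intermediate
16 | 2,2-dibromo-5-{4-[4-bromo-5-methoxy-2-(methoxymethoxy)phenyl]but-2-yn-1-yl}cyclohexane-1,3-dione | O=C1CC(CC#CCc2cc(OC)c(Br)cc2OCOC)CC(=O)C1(Br)Br | intermediate
17 | 2-bromo-5-{4-[4-bromo-5-methoxy-2-(methoxymethoxy)phenyl]but-2-yn-1-yl}benzene-1,3-diol | COCOc1cc(Br)c(OC)cc1CC#CCc1cc(O)c(Br)c(O)c1 | intermediate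
18 | 2-bromo-5-{(2Z)-4-[4-bromo-5-methoxy-2-(methoxymethoxy)phenyl]but-2-en-1-yl}benzene-1,3-diol | COCOc1cc(Br)c(OC)cc1C/C=C\Cc1cc(O)c(Br)c(O)c1 | intermediate
19 | colpol, 2-bromo-5-[(2Z)-4-(4-bromo-2-hydroxy-5-methoxyphenyl)but-2-en-1-yl]benzene-1,3-diol | COc1cc(C/C=C\Cc2cc(O)c(Br)c(O)c2)c(O)cc1Br | target

Total step count: 11.
Longest linear sequence: 11 steps, from 1 to 19; compounds 6, 8 and 11 are purchased.

Steps most likely to fail

Step 7. Deprotonation of the propargylic C5–H2 of 10, either before conjugate addition or after retro-Michael reversal during the hot alkoxide stage, would move the unsaturation into conjugation and divert material from ring closure. The fallback sets out from 7 and comes back at 13. It exchanges the roles of donor and acceptor, so that the acceptor is an enoate whose gamma-hydrogens are markedly less acidic than those of the ketone. Oxidation of 7 as in step 6 and trapping of 9 with methyl (triphenylphosphoranylidene)acetate should give methyl (E)-7-[4-bromo-5-methoxy-2-(methoxymethoxy)phenyl]hept-2-en-5-ynoate F1. Methyl acetoacetate with NaOMe in MeOH should add through its C2 to the enoate and give dimethyl 2-acetyl-3-{4-[4-bromo-5-methoxy-2-(methoxymethoxy)phenyl]but-2-yn-1-yl}pentanedioate F2. Claisen closure of the acetyl methyl group onto the distal ester then leads to the same dione ester 13; this is the classical acetoacetate–enoate route to dihydroresorcinols.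

Step 9. Electrophilic bromine may be lost to the basic medium before it reaches C4, so that the ring stalls at the monobromide oxidation level. It may also be passed on to the freshly formed resorcinol or to ring A, giving over-bromination. The fallback sets out from 15 and comes back at 17; it separates bromination from dehydrogenation so that no bromine has to migrate. One equivalent of NBS in CH2Cl2 at 0 °C should give 2-bromo-5-{4-[4-bromo-5-methoxy-2-(methoxymethoxy)phenyl]but-2-yn-1-yl}cyclohexane-1,3-dione F3. TMSOTf and Et3N should convert it into 2-bromo-5-{4-[4-bromo-5-methoxy-2-(methoxymethoxy)phenyl]but-2-yn-1-yl}-1,3-bis(trimethylsilyloxy)cyclohexa-1,3-diene F4. DDQ should dehydrogenate this electron-rich diene to 2-bromo-5-{4-[4-bromo-5-methoxy-2-(methoxymethoxy)phenyl]but-2-yn-1-yl}-1,3-bis(trimethylsilyloxy)benzene F5, and K2CO3 in MeOH during work-up removes both silyl groups to return 17.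

Step 6. Propargyl-to-allenyl isomerisation of the aldehyde, or a base-induced shift of the new enone double bond, may compete with olefination under the weakly basic ylide. The fallback sets out from 5 and comes back at 10; no beta,gamma-unsaturated aldehyde is formed. Copper-catalysed coupling of 5 with pent-1-en-4-yne (CuI cat., K2CO3, DMF, rt) should give 1-bromo-4-(hex-5-en-2-yn-1-yl)-2-methoxy-5-(methoxymethoxy)benzene F6. Cross-metathesis of its terminal alkene with but-3-en-2-one (second-generation Hoveyda–Grubbs catalyst, CH2Cl2, 40 °C) should then install the E-enone of 10 directly.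

Further compounds
F1 | step 7 | methyl (E)-7-[4-bromo-5-methoxy-2-(methoxymethoxy)phenyl]hept-2-en-5-ynoate | COC(=O)/C=C/CC#CCc1cc(OC)c(Br)cc1OCOC
F2 | step 7 | dimethyl 2-acetyl-3-{4-[4-bromo-5-methoxy-2-(methoxymethoxy)phenyl]but-2-yn-1-yl}pentanedioate | COC(=O)CC(CC#CCc1cc(OC)c(Br)cc1OCOC)C(C(C)=O)C(=O)OC
F3 | step 9 | 2-bromo-5-{4-[4-bromo-5-methoxy-2-(methoxymethoxy)phenyl]but-2-yn-1-yl}cyclohexane-1,3-dione | O=C1CC(CC#CCc2cc(OC)c(Br)cc2OCOC)CC(=O)C1Br
F4 | step 9 | 2-bromo-5-{4-[4-bromo-5-methoxy-2-(methoxymethoxy)phenyl]but-2-yn-1-yl}-1,3-bis(trimethylsilyloxy)cyclohexa-1,3-diene | C[Si](C)(C)OC1=C(Br)C(O[Si](C)(C)C)=CC(CC#CCc2cc(OC)c(Br)cc2OCOC)C1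
F5 | step 9 | 2-bromo-5-{4-[4-bromo-5-methoxy-2-(methoxymethoxy)phenyl]but-2-yn-1-yl}-1,3-bis(trimethylsilyloxy)benzene | C[Si](C)(C)Oc1cc(CC#CCc2cc(OC)c(Br)cc2OCOC)cc(O[Si](C)(C)C)c1Br
F6 | step 6 | 1-bromo-4-(hex-5-en-2-yn-1-yl)-2-methoxy-5-(methoxymethoxy)benzene | C=CCC#CCc1cc(OC)c(Br)cc1OCOC
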